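The chroman ring is disconnected across C3–C4 and O1–C8a, which splits the target into its two aromatic halves. The key step is a one-pot formal [3+3] annulation. An (S)-aryloxirane on ring B, released from chlorohydrin 8, is opened at the benzylic carbon C3 by the Grignard reagent of benzyl chloride 12 (C3–C4, inversion). The liberated C2 alkoxide then closes onto C8a through the aryne formed by loss of HF across C8–C8a (O1–C8a). The step exploits that C3 is benzylic to the 2',4'-dioxygenated ring B, and that H8 lies between fluorine and the C7 oxygen, so the 3-alkoxyaryne accepts oxygen at C8a.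

Key step: step 9

Assumption (chemistry): C3 of the target is (R). The (R,R)-TsDPEN–Ru catalyst is taken to reduce 7 with the facial sense known for 2-chloroacetophenone, which corresponds to the (1S)-chlorohydrin.

Step 1
Reactants: 1 1-(2,4-dihydroxyphenyl)ethan-1-one; 2 1-bromo-3-methylbut-2-ene (prenyl bromide)
Product: 3 1-[2,4-dihydroxy-3-(3-methylbut-2-en-1-yl)phenyl]ethan-1-one
Conditions: KOH (10% aq), 0 → 25 °C
Reagents that add atoms: none
Why: C-alkylation of the resorcinolate in water (phenoxide C-prenylation), where the carbon between the two oxygens is the most electron-rich ring position and solvation of oxygen disfavours O-alkylation, should give the 3-prenyl ketone; no stereocentre is formed.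

Step 2
Reactants: 3 1-[2,4-dihydroxy-3-(3-methylbut-2-en-1-yl)phenyl]ethan-1-one; 4 3-methylbut-2-enal (prenal)
Product: 5 1-[7-hydroxy-2,2-dimethyl-8-(3-methylbut-2-en-1-yl)-2H-chromen-6-yl]ethan-1-one
Conditions: ethylenediammonium diacetate (cat.), xylene, 140 °C
Reagents that add atoms: none
Why: Amine-catalysed condensation of prenal at C5 (ortho to the free 4-OH), dehydration to an ortho-quinone methide and oxa-6π electrocyclisation (chromene annulation) close the 2,2-dimethylpyran, and only the linear chromene can form because C3 carries the prenyl group and the 2-OH is hydrogen-bonded to the ketone.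

Step 3
Reactants: 5 1-[7-hydroxy-2,2-dimethyl-8-(3-methylbut-2-en-1-yl)-2H-chromen-6-yl]ethan-1-one
Product: 6 1-[7-(methoxymethoxy)-2,2-dimethyl-8-(3-methylbut-2-en-1-yl)-2H-chromen-6-yl]ethan-1-one
Conditions: MOMCl, K2CO3, acetone, 56 °C
Reagents that add atoms: chloromethyl methyl ether (MOMCl), COCCl
Why: Williamson-type O-alkylation protects the chelated phenol as its MOM ether, which is stable to the enolate, Grignard and amide bases used later.

Step 4
Reactants: 6 1-[7-(methoxymethoxy)-2,2-dimethyl-8-(3-methylbut-2-en-1-yl)-2H-chromen-6-yl]ethan-1-one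
Product: 7 2-chloro-1-[7-(methoxymethoxy)-2,2-dimethyl-8-(3-methylbut-2-en-1-yl)-2H-chromen-6-yl]ethan-1-one
Conditions: LDA, THF, −78 °C; then TsCl, −78 → 0 °C
Reagents that add atoms: p-toluenesulfonyl chloride (TsCl), Cc1ccc(cc1)S(Cl)(=O)=O
Why: The kinetic lithium enolate of the methyl ketone takes up chlorine from TsCl acting as a Cl+ donor (enolate α-chlorination), a reagent that should not touch the prenyl or chromene double bonds.

Step 5
Reactants: 7 2-chloro-1-[7-(methoxymethoxy)-2,2-dimethyl-8-(3-methylbut-2-en-1-yl)-2H-chromen-6-yl]ethan-1-one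
Product: 8 (1S)-2-chloro-1-[7-(methoxymethoxy)-2,2-dimethyl-8-(3-methylbut-2-en-1-yl)-2H-chromen-6-yl]ethan-1-ol
Conditions: RuCl[(R,R)-TsDPEN](p-cymene) (1 mol %), HCO2H–Et3N (5:2), EtOAc, 25 °C
Reagents that add atoms: none
Why: Noyori–Ikariya asymmetric transfer hydrogenation, in which the (R,R)-TsDPEN–Ru hydride distinguishes the aryl group from CH2Cl, should set the (1S) carbinol centre and leave chlorine and the isolated alkenes untouched.

Step 6
Reactants: 9 2-fluoro-4-hydroxybenzaldehyde
Product: 10 2-fluoro-4-(methoxymethoxy)benzaldehyde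
Conditions: MOMCl, K2CO3, acetone, 0 → 25 °C
Reagents that add atoms: chloromethyl methyl ether (MOMCl), COCCl
Why: Williamson-type O-alkylation of the acidic para-formyl phenol installs the MOM group that masks the 7-OH and later acidifies H8.

Step 7
Reactants: 10 2-fluoro-4-(methoxymethoxy)benzaldehyde
Product: 11 [2-fluoro-4-(methoxymethoxy)phenyl]methanol
Conditions: NaBH4, MeOH, 0 °C
Reagents that add atoms: none
Why: Borohydride reduction of the aldehyde gives the benzylic alcohol without affecting the aryl fluoride or the acetal.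

Step 8
Reactants: 11 [2-fluoro-4-(methoxymethoxy)phenyl]methanol
Product: 12 1-(chloromethyl)-2-fluoro-4-(methoxymethoxy)benzene
Conditions: PPh3, N-chlorosuccinimide, THF, 0 °C
Reagents that add atoms: N-chlorosuccinimide (NCS), O=C1CCC(=O)N1Cl
Why: Appel-type deoxychlorination proceeds through the alkoxyphosphonium salt under neutral conditions, so the acid-labile MOM acetal should survive.

Step 9
Reactants: 8 (1S)-2-chloro-1-[7-(methoxymethoxy)-2,2-dimethyl-8-(3-methylbut-2-en-1-yl)-2H-chromen-6-yl]ethan-1-ol; 12 1-(chloromethyl)-2-fluoro-4-(methoxymethoxy)benzene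
Product: 16 (3R)-7-(methoxymethoxy)-3-[7-(methoxymethoxy)-2,2-dimethyl-8-(3-methylbut-2-en-1-yl)-2H-chromen-6-yl]-3,4-dihydro-2H-chromene, via benzylic Grignard reagent 13 (not isolated), via (S)-aryloxirane 14 (not isolated), via (R)-fluoro alkoxide 15 (not isolated)
Conditions: 12, Mg, THF, 0 °C; separately 8, NaH, THF, 0 → 25 °C; then 13 (1.3 equiv), Et2O–THF, −40 → 0 °C; then LiTMP, −78 → 25 °C; aq NH4Cl
Reagents that add atoms: none
Why: The sodium alkoxide of 8 closes to the (S)-oxirane 14, whose Mg-activated benzylic carbon C3 is attacked by the benzylic carbon C4 of 13 in a borderline SN2 opening that forms C3–C4 and leaves the C2 alkoxide 15. LiTMP then removes H8 (flanked by F and OMOM), LiF is lost, and the tethered alkoxide adds to the resulting 7-alkoxyaryne at C8a to form O1–C8a, the C8 anion being protonated on work-up. The closest known reaction types are the benzylic ring opening of aryl oxiranes by allyl- and benzyl-type Grignard reagents and the aryne (elimination–addition) ring closure of ω-(2-halophenyl)alkoxides. The pyran ring closes by 6-exo attack of O1 on the proximal aryne carbon C8a, and direct SNAr at C8a would give the same product. C3 is not created but inverted: C4 enters anti to the departing oxirane oxygen, so the (S)-oxirane should give (R)-C3, and the cyclisation does not touch it. The step needs attack at C3 and not C2, which the 2'-OMOM and 4'-O donors of ring B secure by polarising the benzylic C–O bond, and addition at C8a and not C8, which the tether and the normal meta-selectivity of 3-alkoxyarynes secure.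

Step 10
Reactants: 16 (3R)-7-(methoxymethoxy)-3-[7-(methoxymethoxy)-2,2-dimethyl-8-(3-methylbut-2-en-1-yl)-2H-chromen-6-yl]-3,4-dihydro-2H-chromene
Product: 17 (3R)-3-[7-hydroxy-2,2-dimethyl-8-(3-methylbut-2-en-1-yl)-2H-chromen-6-yl]-3,4-dihydro-2H-chromen-7-ol
Conditions: HCl (2 M aq), MeOH, 40 °C
Reagents that add atoms: none
Why: Acid-catalysed transacetalisation with methanol (MOM cleavage) frees both phenols under conditions mild enough that the 3'-prenyl group and the 2H-chromene are not expected to cyclise or add methanol, and C3 is untouched.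

Compound list
1 | 1-(2,4-dihydroxyphenyl)ethan-1-one | CC(=O)c1ccc(O)cc1O | starting material
2 | 1-bromo-3-methylbut-2-ene | CC(C)=CCBr | starting material
3 | 1-[2,4-dihydroxy-3-(3-methylbut-2-en-1-yl)phenyl]ethan-1-one | CC(=O)c1ccc(O)c(CC=C(C)C)c1O | intermediate
4 | 3-methylbut-2-enal | CC(C)=CC=O | starting material
5 | 1-[7-hydroxy-2,2-dimethyl-8-(3-methylbut-2-en-1-yl)-2H-chromen-6-yl]ethan-1-one | CC(C)=CCc1c(O)c(C(C)=O)cc2c1OC(C)(C)C=C2 | intermediate
6 | 1-[7-(methoxymethoxy)-2,2-dimethyl-8-(3-methylbut-2-en-1-yl)-2H-chromen-6-yl]ethan-1-one | CC(C)=CCc1c(OCOC)c(C(C)=O)cc2c1OC(C)(C)C=C2 | intermediate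
7 | 2-chloro-1-[7-(methoxymethoxy)-2,2-dimethyl-8-(3-methylbut-2-en-1-yl)-2H-chromen-6-yl]ethan-1-one | CC(C)=CCc1c(OCOC)c(C(=O)CCl)cc2c1OC(C)(C)C=C2 | intermediate
8 | (1S)-2-chloro-1-[7-(methoxymethoxy)-2,2-dimethyl-8-(3-methylbut-2-en-1-yl)-2H-chromen-6-yl]ethan-1-ol | CC(C)=CCc1c(OCOC)c([C@H](O)CCl)cc2c1OC(C)(C)C=C2 | intermediate
9 | 2-fluoro-4-hydroxybenzaldehyde | O=Cc1ccc(O)cc1F | starting material
10 | 2-fluoro-4-(methoxymethoxy)benzaldehyde | O=Cc1ccc(OCOC)cc1F | intermediate
11 | [2-fluoro-4-(methoxymethoxy)phenyl]methanol | OCc1ccc(OCOC)cc1F | intermediate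
12 | 1-(chloromethyl)-2-fluoro-4-(methoxymethoxy)benzene | ClCc1ccc(OCOC)cc1F | intermediate
13 | {[2-fluoro-4-(methoxymethoxy)phenyl]methyl}magnesium chloride | Cl[Mg]Cc1ccc(OCOC)cc1F | intermediate
14 | (2S)-2-[7-(methoxymethoxy)-2,2-dimethyl-8-(3-methylbut-2-en-1-yl)-2H-chromen-6-yl]oxirane | CC(C)=CCc1c(OCOC)c([C@H]3CO3)cc2c1OC(C)(C)C=C2 | intermediate
15 | (2R)-3-[2-fluoro-4-(methoxymethoxy)phenyl]-2-[7-(methoxymethoxy)-2,2-dimethyl-8-(3-methylbut-2-en-1-yl)-2H-chromen-6-yl]propan-1-ol (present in the flask as its chloromagnesium alkoxide) | CC(C)=CCc1c(OCOC)c([C@H](CO)Cc3ccc(OCOC)cc3F)cc2c1OC(C)(C)C=C2 | intermediate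
16 | (3R)-7-(methoxymethoxy)-3-[7-(methoxymethoxy)-2,2-dimethyl-8-(3-methylbut-2-en-1-yl)-2H-chromen-6-yl]-3,4-dihydro-2H-chromene | CC(C)=CCc1c(OCOC)c([C@@H]3COc4cc(OCOC)ccc4C3)cc2c1OC(C)(C)C=C2 | intermediate
17 | (3R)-3-[7-hydroxy-2,2-dimethyl-8-(3-methylbut-2-en-1-yl)-2H-chromen-6-yl]-3,4-dihydro-2H-chromen-7-ol | CC(C)=CCc1c(O)c([C@@H]2COc3cc(O)ccc3C2)cc2c1OC(C)(C)C=C2 | target

Total step count: 10 (steps 6–8 build the ring-A branch). Longest linear sequence: 7 steps (1–5, 9, 10).

Steps most likely to fail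

Step 9. The electron-rich benzylic C–O bond of 14 may ionise before C–C bond formation. That would erode the stereochemical fidelity at C3 or divert the oxirane by 1,2-hydride shift to the arylacetaldehyde, which the Grignard reagent would then attack at the carbonyl. Wurtz coupling during formation of 13 is a further loss channel. The fallback separates the two bond formations and relies on auxiliary control. It sets out from 8: NaH closes it to 14, and a catalytic Lewis acid (InCl3) then promotes the 1,2-hydride shift deliberately to give the arylacetaldehyde F1. Chlorite oxidation (NaClO2, NaH2PO4, 2-methylbut-2-ene) should give the arylacetic acid F2. Acylation of lithiated (R)-4-benzyl-1,3-oxazolidin-2-one through the pivaloyl mixed anhydride should give the N-acyl oxazolidinone F3. Enolate alkylation (NaHMDS, 12, NaI, THF, −78 °C) should give the (2R)-alkylated imide F4, by the usual sense of this auxiliary. Reduction with LiBH4 returns to the route at 15, which is cyclised with LiTMP to 16.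

Step 1. Competing O-alkylation, alkylation at C5 and double prenylation may leave little of the 3-C-prenyl ketone. The fallback delivers the prenyl group by sigmatropic rearrangement and sets out from 1. O-alkylation of the 4-OH with 3-chloro-3-methylbut-1-yne (K2CO3, KI, CuI cat., acetone) should give the propargylic aryl ether F5. Semi-hydrogenation (Pd/CaCO3–Pb, quinoline, H2) should give the 1,1-dimethylallyl aryl ether F6. Aromatic Claisen rearrangement (N,N-diethylaniline, heat) should then place a prenyl group at C3, between the two oxygens, and return to the route at 3.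

Step 4. Over-chlorination of the enolate and aldol self-condensation of the methyl ketone may consume 6. The fallback replaces chlorine by oxygen and sets out from 6. Enolate hydroxylation (LiHMDS, then 2-(phenylsulfonyl)-3-phenyloxaziridine) should give the α-hydroxy ketone F7. Transfer hydrogenation under the conditions of step 5 should give the (S)-diol F8. Tin-catalysed sulfonylation of the primary hydroxyl (TsCl, Bu2SnO cat., Et3N) should give the primary tosylate F9, which NaH closes to the oxirane; the route is rejoined at 14 within step 9.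

Further compounds
F1 | step 9 | 2-[7-(methoxymethoxy)-2,2-dimethyl-8-(3-methylbut-2-en-1-yl)-2H-chromen-6-yl]acetaldehyde | CC(C)=CCc1c(OCOC)c(CC=O)cc2c1OC(C)(C)C=C2
F2 | step 9 | 2-[7-(methoxymethoxy)-2,2-dimethyl-8-(3-methylbut-2-en-1-yl)-2H-chromen-6-yl]acetic acid | CC(C)=CCc1c(OCOC)c(CC(=O)O)cc2c1OC(C)(C)C=C2
F3 | step 9 | (4R)-4-benzyl-3-{[7-(methoxymethoxy)-2,2-dimethyl-8-(3-methylbut-2-en-1-yl)-2H-chromen-6-yl]acetyl}-1,3-oxazolidin-2-one | CC(C)=CCc1c(OCOC)c(CC(=O)N3[C@H](Cc4ccccc4)COC3=O)cc2c1OC(C)(C)C=C2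
F4 | step 9 | (4R)-4-benzyl-3-{(2R)-3-[2-fluoro-4-(methoxymethoxy)phenyl]-2-[7-(methoxymethoxy)-2,2-dimethyl-8-(3-methylbut-2-en-1-yl)-2H-chromen-6-yl]propanoyl}-1,3-oxazolidin-2-one | CC(C)=CCc1c(OCOC)c([C@@H](Cc3ccc(OCOC)cc3F)C(=O)N4[C@H](Cc5ccccc5)COC4=O)cc2c1OC(C)(C)C=C2
F5 | step 1 | 1-{2-hydroxy-4-[(2-methylbut-3-yn-2-yl)oxy]phenyl}ethan-1-one | CC(=O)c1ccc(OC(C)(C)C#C)cc1O
F6 | step 1 | 1-{2-hydroxy-4-[(2-methylbut-3-en-2-yl)oxy]phenyl}ethan-1-one | CC(=O)c1ccc(OC(C)(C)C=C)cc1O
F7 | step 4 | 2-hydroxy-1-[7-(methoxymethoxy)-2,2-dimethyl-8-(3-methylbut-2-en-1-yl)-2H-chromen-6-yl]ethan-1-one | CC(C)=CCc1c(OCOC)c(C(=O)CO)cc2c1OC(C)(C)C=C2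
F8 | step 4 | (1S)-1-[7-(methoxymethoxy)-2,2-dimethyl-8-(3-methylbut-2-en-1-yl)-2H-chromen-6-yl]ethane-1,2-diol | CC(C)=CCc1c(OCOC)c([C@H](O)CO)cc2c1OC(C)(C)C=C2
F9 | step 4 | (2S)-2-hydroxy-2-[7-(methoxymethoxy)-2,2-dimethyl-8-(3-methylbut-2-en-1-yl)-2H-chromen-6-yl]ethyl 4-methylbenzenesulfonate | CC(C)=CCc1c(OCOC)c([C@H](O)COS(=O)(=O)c3ccc(C)cc3)cc2c1OC(C)(C)C=C2
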